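Overlay the earlier runs in percent of the substrate charged, as I did first.

| flask | substrate | partner | protic impurity | remark | time |
|---|---|---|---|---|---|
| ochre | 34 mM | 40.8 mM | 0.68 mM | run made earlier |  |
| amber | 17 mM | 40.8 mM | 0.68 mM | run made earlier |  |
| violet | 26 mM | 40.8 mM | 0.68 mM | run made earlier |  |
| epsilon | 34 mM | 40.8 mM (fed, over 5.0 h) | 0.680 mM | all else is in the flask from the start; the feed brings no volume worth counting | 8.0 h |
| gamma | 34 mM | 40.8 mM | 0.680 mM | everything together at the start | 8.0 h |
| beta | 34 mM (fed, over 5.0 h) | 40.8 mM | 0.680 mM | all else is in the flask from the start; the feed brings no volume worth counting | 8.0 h |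

- ochre (time / h: target / %, substrate / %): 0.667: 4.7, 90.3; 1.33: 7.9, 83.6; 2.00: 9.6, 79.8; 3.00: 9.7, 76.5; 4.00: 8.7, 74.6; 5.00: 8.3, 73.9
- amber (time / h: target / %, substrate / %): 0.250: 1.3, 95.7; 0.667: 4.6, 90.0; 1.33: 7.9, 83.4; 2.00: 9.8, 79.8; 3.00: 9.5, 75.6; 4.00: 10.0, 73.3; 5.00: 9.7, 72.5
- violet (time / h: target / %, substrate / %): 0.667: 4.2, 89.9; 1.33: 7.7, 83.6; 2.00: 9.7, 79.2; 3.00: 9.7, 76.0; 4.00: 9.4, 74.1; 5.00: 8.9, 72.9

(each reading ± 0.3 percentage points)



1. the flask that comes out highest in amount of target, in percent of the substrate charged, or "all alike" when all lie within 1.5 percentage points (epsilon / gamma / beta / all alike)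
2. target at the end, in percent of the substrate charged, epsilon
3. target at the end, in percent of the substrate charged, gamma
4. target at the end, in percent of the substrate charged, beta

At 0.667 h ochre stood at 90.3 % substrate and amber at 90.0 %, though ochre held twice amber's charge, so I read the early loss as first order in substrate. Amber's slope at the start was 0.172 /h, in fractions of the charge. Its curve then bent towards a level of 27.5 % lost at 5.00 h. I drew the starting tangent up to that level, and they crossed at 1.60 h, a reading I named the working window: the time at which the flask passed from its starting rate to its level.

Amber's target bent near the same place. Its tangent through 4.6 % at 0.667 h met the reading of 9.8 % at 1.42 h. Ochre's target then drifted to 8.3 % at 5.00 h, and since gamma has ochre's recipe, I expected about that level for gamma.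

Beta feeds its substrate over 5.0 h, longer than the window. I let the flask's strength fade exponentially with the window. The substrate present at any time is then that time's fraction of the feed, and its mean under the fading strength is the window over the feed time, 32.0 %. So I reckoned beta at that share of ochre's level, 2.65 %. Ochre, amber and violet each held the partner at 40.8 mM, so I drew no number for epsilon from the window.

The forecast put epsilon highest, with 9.2 % for epsilon, 8.6 % for gamma and 4.1 % for beta, on the ground that “Substrate fed late meets little partner”, and my figure for beta was lower.

The flasks gave 15.6 % in epsilon, 8.18 % in gamma and 2.85 % in beta, and epsilon stood highest.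

    substrate ⇌ open intermediate (K = 0.118, k = 0.235 /h)
    partner → second intermediate (k = 1.91 /h)
    open intermediate + second intermediate → target (k = 252 /M/h)
    2 second intermediate → homo product (k = 232 /M/h)
    partner + protic impurity → quenched reagent (k = 63.2 /M/h)
    target ⇌ isomer of the product (K = 1.30, k = 0.470 /h)

In beta the path from partner to second intermediate had done half of its turnover up to the end by 0.360 h, earlier than my window, when the feed had brought 7.20 % of the substrate. Beta's target was 34.8 % of gamma's, against the share of 32.0 % from the window. The neighbour of beta charged with 8.5 mM of substrate, below amber's 17 mM, came by the same share to 2.65 %, and that flask gave more, 4.27 %.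

All runs are simulated with constants of no real substance, and the scatter is random.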